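**Retrosynthetic overview**

1. Cembrane numbering is used: C1 ring-fusion CH, C2 ring CH2, C3 and C13 the two pyran OCH carbons, C4 and C8 the methyl carbinols, C6=C7 the Z olefin, C12 the CHCH3, C14 the lactone OCH, C15–C17 the methylidene-lactone carbons.
2. Last C–C disconnection is C7–C8: Ni/Cr addition of the (Z)-C6=C7 alkenyl iodide to the C8 methyl ketone, run in the same flask directly after the pyran closure O13→C3 (6-exo opening of a C3–C4 epoxide), so the tricycle arises from a monocyclic lactone.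
3. Enabling feature: the cis-fused γ-lactone (O, C16, C15, C1, C14) holds the C13 oxygen next to C3, and the resulting cis-2,6-disubstituted tetrahydropyran (O, C3, C2, C1, C14, C13) carries both arms on the same side, so C7 and C8 meet in a 12-membered oxa-bridged (14-membered carbocyclic) ring.
4. Lactone 22 comes from a Cr(II) allylation/lactonisation of α-silyloxy aldehyde 9 (C8–C14) with achiral bromide 20 (C1–C7, C15–C17), which relays C14 and C1 from C13; C12/C13 come from one catalytic crotylboration and C3/C4 from a Shi epoxidation.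
5. Ring order: γ-lactone (step 11), then tetrahydropyran and macrocycle (both in step 13).

Key step: step 13

Remark: 1-(trimethylsilyl)penta-1,4-diyne (10) and the L-fructose-derived (ent) Shi ketone are taken as purchasable, and the 8R outcome of the ring closure is a stereochemical expectation, not an established result.

**Route**

Step 1
Reactants: 1 (E)-cinnamaldehyde; 2 2-[(2Z)-but-2-en-1-yl]-4,4,5,5-tetramethyl-1,3,2-dioxaborolane
Product: 3 (1E,3S,4S)-4-methyl-1-phenylhexa-1,5-dien-3-ol
Conditions: (R)-TRIP (5 mol%), toluene, −30 °C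
Reagents that add atoms: none
Why: Chiral phosphoric acid-catalysed crotylboration through a closed chair transition state, in which the (Z)-crotyl boronate gives the syn relationship (C12 methyl, C13 oxygen) and the catalyst directs addition to the Re face of the aldehyde, should set both centres (3S,4S).

Step 2
Reactants: 3 (1E,3S,4S)-4-methyl-1-phenylhexa-1,5-dien-3-ol
Product: 4 triethyl{[(1E,3S,4S)-4-methyl-1-phenylhexa-1,5-dien-3-yl]oxy}silane
Conditions: TESCl, imidazole, CH2Cl2, 0 °C → rt
Reagents that add atoms: chlorotriethylsilane CC[Si](Cl)(CC)CC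
Why: Silyl ether formation masks the C13 hydroxyl for the borane, ozone and chromium steps and makes it the non-chelating α-substituent needed in step 11, with no stereocentre touched.

Step 3
Reactants: 4 triethyl{[(1E,3S,4S)-4-methyl-1-phenylhexa-1,5-dien-3-yl]oxy}silane; 5 bromoacetone
Product: 7 (5S,6R,7E)-5-methyl-8-phenyl-6-[(triethylsilyl)oxy]oct-7-en-2-one, via trialkylborane 6 (not isolated)
Conditions: 9-BBN, THF, 0 °C → rt; then 5, potassium 2,6-di-tert-butylphenoxide, THF, 0 °C → rt
Reagents that add atoms: none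
Why: Anti-Markovnikov hydroboration of the terminal vinyl group (selective over the 1,2-disubstituted styryl olefin) followed by α-alkylation of the α-bromo ketone by the B-alkyl group (boron ate complex, 1,2-migration with loss of bromide) should extend the chain by three carbons to the methyl ketone without touching C12 or C13.

Step 4
Reactants: 7 (5S,6R,7E)-5-methyl-8-phenyl-6-[(triethylsilyl)oxy]oct-7-en-2-one
Product: 9 (2R,3S)-3-methyl-7-oxo-2-[(triethylsilyl)oxy]octanal, via ozonide 8 (not isolated)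
Conditions: O3, CH2Cl2, −78 °C; then PPh3, −78 °C → rt
Reagents that add atoms: ozone [O-][O+]=O
Why: Ozonolysis with reductive work-up cleaves the only remaining olefin, the styryl group, and should unveil the C14 aldehyde without epimerising the α-silyloxy centre.

Step 5
Reactants: 10 trimethyl(penta-1,4-diyn-1-yl)silane; 11 oxirane
Product: 13 (3E)-4-methyl-7-(trimethylsilyl)hept-3-en-6-yn-1-ol, via alkenylalane 12 (not isolated)
Conditions: Me3Al, Cp2ZrCl2 (cat.), CH2Cl2, 0 °C → rt; then n-BuLi, THF, −78 °C; 11, −78 → 0 °C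
Reagents that add atoms: trimethylaluminium C[Al](C)C
Why: Zirconium-catalysed carboalumination (Negishi) adds CH3 and Al syn across the terminal alkyne with the metal on the terminal carbon, and the derived alanate opens the epoxide with retention at the alkenyl carbon, which should fix the E trisubstituted C3=C4 olefin while the silylated internal alkyne stays inert.

Step 6
Reactants: 13 (3E)-4-methyl-7-(trimethylsilyl)hept-3-en-6-yn-1-ol
Product: 14 (3E)-7-iodo-4-methylhept-3-en-6-yn-1-ol
Conditions: NIS, AgNO3 (cat.), acetone, rt, dark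
Reagents that add atoms: N-iodosuccinimide O=C1CCC(=O)N1I
Why: Silver-catalysed iododesilylation, in which the silver acetylide formed from the alkynylsilane is iodinated by NIS, should give the 1-iodoalkyne.

Step 7
Reactants: 14 (3E)-7-iodo-4-methylhept-3-en-6-yn-1-ol
Product: 15 (3E,6Z)-7-iodo-4-methylhepta-3,6-dien-1-ol
Conditions: 2-nitrobenzenesulfonyl hydrazide, Et3N, THF/i-PrOH, rt
Reagents that add atoms: none
Why: Diimide generated from the sulfonyl hydrazide transfers H2 syn to the iodoalkyne, the standard access to a (Z)-1-iodoalkene, and reduces the trisubstituted olefin far more slowly.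

Step 8
Reactants: 15 (3E,6Z)-7-iodo-4-methylhepta-3,6-dien-1-ol
Product: 16 (3E,6Z)-7-iodo-4-methylhepta-3,6-dienal
Conditions: Dess–Martin periodinane, NaHCO3, CH2Cl2, 0 °C; used at once
Reagents that add atoms: none
Why: Dess–Martin oxidation under buffered, non-basic conditions should give the β,γ-unsaturated aldehyde without migration of the C3=C4 double bond.

Step 9
Reactants: 16 (3E,6Z)-7-iodo-4-methylhepta-3,6-dienal; 17 methyl propiolate
Product: 19 methyl (5E,8Z)-3-hydroxy-9-iodo-6-methyl-2-methylidenenona-5,8-dienoate (racemic), via vinylalane 18 (not isolated)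
Conditions: i-Bu2AlH, NMO, THF, 0 °C (with 17); then 16, 0 °C → rt
Reagents that add atoms: none
Why: Hydroalumination of the propiolate gives the α-(methoxycarbonyl)vinylalane, which adds 1,2 to the aldehyde (vinylalumination) to give the Morita–Baylis–Hillman-type adduct without an amine base that would conjugate the skipped diene; the carbinol centre is racemic and is destroyed in step 10.

Step 10
Reactants: 19 methyl (5E,8Z)-3-hydroxy-9-iodo-6-methyl-2-methylidenenona-5,8-dienoate
Product: 20 methyl (2Z,5E,8Z)-2-(bromomethyl)-9-iodo-6-methylnona-2,5,8-trienoate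
Conditions: NBS, Me2S, CH2Cl2, 0 °C → rt
Reagents that add atoms: N-bromosuccinimide O=C1CCC(=O)N1Br
Why: Activation of the allylic alcohol as an alkoxysulfonium ion and SN2' attack of bromide transposes the allylic system to the conjugated, thermodynamically preferred (Z)-2-(bromomethyl)enoate.

Step 11
Reactants: 9 (2R,3S)-3-methyl-7-oxo-2-[(triethylsilyl)oxy]octanal; 20 methyl (2Z,5E,8Z)-2-(bromomethyl)-9-iodo-6-methylnona-2,5,8-trienoate
Product: 22 (4R,5S)-4-[(2E,5Z)-6-iodo-3-methylhexa-2,5-dien-1-yl]-3-methylidene-5-[(1R,2S)-2-methyl-6-oxo-1-[(triethylsilyl)oxy]heptyl]oxolan-2-one, via hydroxy ester 21 (not isolated)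
Conditions: CrCl2 (Ni-free), THF, 0 °C → rt; aq. NH4Cl; PPTS (cat.), CH2Cl2, rt
Reagents that add atoms: none
Why: Nozaki–Hiyama-type Barbier allylation, in which the γ-substituted 2-(methoxycarbonyl)allylchromium(III) adds through a chair Zimmerman–Traxler transition state (C1 substituent axial, hence the syn adduct and the cis-lactone) to the Felkin–Anh face of the α-silyloxy aldehyde (13,14-anti), should set C14 and C1 in one event; the aldehyde reacts much faster than the methyl ketone, the alkenyl iodide is inert without nickel, and the chromium alkoxide lactonises.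

Step 12
Reactants: 22 (4R,5S)-4-[(2E,5Z)-6-iodo-3-methylhexa-2,5-dien-1-yl]-3-methylidene-5-[(1R,2S)-2-methyl-6-oxo-1-[(triethylsilyl)oxy]heptyl]oxolan-2-one
Product: 23 (4R,5S)-4-{[(2S,3S)-3-[(2Z)-3-iodoprop-2-en-1-yl]-3-methyloxiran-2-yl]methyl}-3-methylidene-5-[(1R,2S)-2-methyl-6-oxo-1-[(triethylsilyl)oxy]heptyl]oxolan-2-one
Conditions: ent-Shi ketone (30 mol%), Oxone, K2CO3, Bu4NHSO4, MeCN/DMM/aq. borate buffer, 0 °C
Reagents that add atoms: potassium peroxymonosulfate (Oxone) [K+].[O-]S(=O)(=O)OO
Why: Shi asymmetric epoxidation, in which the chiral dioxirane attacks the electron-rich (E)-trisubstituted C3=C4 olefin through the spiro transition state, should give the (3S,4S)-epoxide under catalyst control, while the acrylate-type methylidene and the iodoalkene are too electron-poor to react.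

Step 13
Reactants: 23 (4R,5S)-4-{[(2S,3S)-3-[(2Z)-3-iodoprop-2-en-1-yl]-3-methyloxiran-2-yl]methyl}-3-methylidene-5-[(1R,2S)-2-methyl-6-oxo-1-[(triethylsilyl)oxy]heptyl]oxolan-2-one
Product: 27 (1R,3R,4S,6Z,8R,12S,13R,14S)-3,13-epoxy-4,8-dihydroxycembra-6,15(17)-dien-16,14-olide (CNP0146755.1), via epoxy alcohol 24 (not isolated), via iodo ketone 25 (not isolated), via alkenylchromium 26 (not isolated)
Conditions: (i) CSA (cat.), CH2Cl2/MeOH, 0 °C; Et3N, evaporation; (ii) CrCl2 (excess), NiCl2 (cat.), DMSO/THF, high dilution (slow addition), rt → 40 °C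
Reagents that add atoms: none
Why: Stage (i) is an acid-catalysed epoxy-alcohol cyclisation in which methanolysis of the silyl ether frees the C13 hydroxyl and this opens the protonated epoxide at C3 with inversion, and stage (ii) is a Nozaki–Hiyama–Kishi reaction in which Ni(0) inserts into the C7–I bond, the alkenyl group passes to Cr(III) with retention of the Z geometry and the alkenylchromium adds 1,2 to the C8 ketone. The closest known reactions are 6-exo epoxide openings in polyether synthesis and Ni/Cr macrocyclisations of iodoalkenes onto aldehydes in cembranoid synthesis, together with intramolecular Ni/Cr alkenylations of ketones. The tetrahydropyran closes 6-exo-tet (attack at the secondary C3 instead of 7-endo attack at the tertiary C4, helped by the cis-lactone that holds the C13 oxygen next to C3), and the carbocycle closes as a 14-membered ring (12-membered through the ether oxygen) by carbonyl addition under high dilution. C3 (R) follows stereospecifically from the 3S epoxide carbon by inversion and C4 (S) is carried over from the epoxide, while C8 is set under substrate control: the cis-2,6-tetrahydropyran places both arms on the same face and the C4 hydroxyl can bind the chromium on C7, so the ketone is expected to react with its methyl group on the outside of the forming ring, which corresponds to the 8R carbinol. The step needs the pyran to form before the C7–C8 bond (a C8 hydroxyl would open the epoxide at the tertiary C4), which the order of the two stages secures, and it needs carbonyl-selective addition in the presence of the methylidene lactone and two free hydroxyl groups, which the low basicity of organochromium(III) reagents secures.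

**Compound list**

1 | (E)-cinnamaldehyde | O=C/C=C/c1ccccc1 | starting material
2 | 2-[(2Z)-but-2-en-1-yl]-4,4,5,5-tetramethyl-1,3,2-dioxaborolane | C/C=C\CB1OC(C)(C)C(C)(C)O1 | starting material
3 | (1E,3S,4S)-4-methyl-1-phenylhexa-1,5-dien-3-ol | c1ccccc1/C=C/[C@H](O)[C@@H](C)C=C | intermediate
4 | triethyl{[(1E,3S,4S)-4-methyl-1-phenylhexa-1,5-dien-3-yl]oxy}silane | c1ccccc1/C=C/[C@H](O[Si](CC)(CC)CC)[C@@H](C)C=C | intermediate
5 | bromoacetone | CC(=O)CBr | starting material
6 | 9-[(3S,4R,5E)-3-methyl-6-phenyl-4-[(triethylsilyl)oxy]hex-5-en-1-yl]-9-borabicyclo[3.3.1]nonane | c1ccccc1/C=C/[C@H](O[Si](CC)(CC)CC)[C@@H](C)CCB1C2CCCC1CCC2 | intermediate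
7 | (5S,6R,7E)-5-methyl-8-phenyl-6-[(triethylsilyl)oxy]oct-7-en-2-one | c1ccccc1/C=C/[C@H](O[Si](CC)(CC)CC)[C@@H](C)CCCC(C)=O | intermediate
8 | 3-phenyl-5-[(1R,2S)-2-methyl-6-oxo-1-[(triethylsilyl)oxy]heptyl]-1,2,4-trioxolane (ozonide, mixture at the ring carbons) | c1ccccc1C1OOC(O1)[C@H](O[Si](CC)(CC)CC)[C@@H](C)CCCC(C)=O | intermediate
9 | (2R,3S)-3-methyl-7-oxo-2-[(triethylsilyl)oxy]octanal | O=C[C@H](O[Si](CC)(CC)CC)[C@@H](C)CCCC(C)=O | intermediate
10 | trimethyl(penta-1,4-diyn-1-yl)silane | C#CCC#C[Si](C)(C)C | starting material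
11 | oxirane | C1CO1 | starting material
12 | dimethyl[(1E)-2-methyl-5-(trimethylsilyl)pent-1-en-4-yn-1-yl]alane | C[Al](C)/C=C(\C)CC#C[Si](C)(C)C | intermediate
13 | (3E)-4-methyl-7-(trimethylsilyl)hept-3-en-6-yn-1-ol | OCC/C=C(\C)CC#C[Si](C)(C)C | intermediate
14 | (3E)-7-iodo-4-methylhept-3-en-6-yn-1-ol | OCC/C=C(\C)CC#CI | intermediate
15 | (3E,6Z)-7-iodo-4-methylhepta-3,6-dien-1-ol | OCC/C=C(\C)C/C=C\I | intermediate
16 | (3E,6Z)-7-iodo-4-methylhepta-3,6-dienal | O=CC/C=C(\C)C/C=C\I | intermediate
17 | methyl propiolate | C#CC(=O)OC | starting material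
18 | methyl 2-(diisobutylalumanyl)prop-2-enoate | C=C(C(=O)OC)[Al](CC(C)C)CC(C)C | intermediate
19 | methyl (5E,8Z)-3-hydroxy-9-iodo-6-methyl-2-methylidenenona-5,8-dienoate (racemic) | C=C(C(=O)OC)C(O)C/C=C(\C)C/C=C\I | intermediate
20 | methyl (2Z,5E,8Z)-2-(bromomethyl)-9-iodo-6-methylnona-2,5,8-trienoate | BrC/C(C(=O)OC)=C\C/C=C(\C)C/C=C\I | intermediate
21 | methyl (3R,4S,5R,6S)-4-hydroxy-3-[(2E,5Z)-6-iodo-3-methylhexa-2,5-dien-1-yl]-6-methyl-2-methylidene-10-oxo-5-[(triethylsilyl)oxy]undecanoate | C=C(C(=O)OC)[C@@H](C/C=C(\C)C/C=C\I)[C@H](O)[C@H](O[Si](CC)(CC)CC)[C@@H](C)CCCC(C)=O | intermediate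
22 | (4R,5S)-4-[(2E,5Z)-6-iodo-3-methylhexa-2,5-dien-1-yl]-3-methylidene-5-[(1R,2S)-2-methyl-6-oxo-1-[(triethylsilyl)oxy]heptyl]oxolan-2-one | C=C1C(=O)O[C@H]([C@H](O[Si](CC)(CC)CC)[C@@H](C)CCCC(C)=O)[C@@H]1C/C=C(\C)C/C=C\I | intermediate
23 | (4R,5S)-4-{[(2S,3S)-3-[(2Z)-3-iodoprop-2-en-1-yl]-3-methyloxiran-2-yl]methyl}-3-methylidene-5-[(1R,2S)-2-methyl-6-oxo-1-[(triethylsilyl)oxy]heptyl]oxolan-2-one | C=C1C(=O)O[C@H]([C@H](O[Si](CC)(CC)CC)[C@@H](C)CCCC(C)=O)[C@@H]1C[C@@H]2O[C@@]2(C)C/C=C\I | intermediate
24 | (4R,5S)-5-[(1R,2S)-1-hydroxy-2-methyl-6-oxoheptyl]-4-{[(2S,3S)-3-[(2Z)-3-iodoprop-2-en-1-yl]-3-methyloxiran-2-yl]methyl}-3-methylideneoxolan-2-one | C=C1C(=O)O[C@H]([C@H](O)[C@@H](C)CCCC(C)=O)[C@@H]1C[C@@H]2O[C@@]2(C)C/C=C\I | intermediate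
25 | (3aR,5R,7R,7aS)-5-[(2S,4Z)-2-hydroxy-5-iodopent-4-en-2-yl]-3-methylidene-7-[(2S)-6-oxoheptan-2-yl]hexahydro-2H-furo[2,3-c]pyran-2-one | C=C1C(=O)O[C@@H]2[C@@H]([C@H](CCCC(C)=O)C)O[C@@H]([C@@](C)(O)C/C=C\I)C[C@H]12 | intermediate
26 | (Z)-alkenylchromium(III) dichloride of 25 (CrCl2 in place of iodine at C7) | C=C1C(=O)O[C@@H]2[C@@H]([C@H](CCCC(C)=O)C)O[C@@H]([C@@](C)(O)C/C=C\[Cr](Cl)Cl)C[C@H]12 | intermediate
27 | (1R,3R,4S,6Z,8R,12S,13R,14S)-3,13-epoxy-4,8-dihydroxycembra-6,15(17)-dien-16,14-olide (CNP0146755.1) | C=C1C(=O)O[C@@H]2[C@@H]3O[C@H](C[C@H]12)[C@@](C)(O)C/C=C\[C@](C)(O)CCC[C@@H]3C | target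

**Step count**

Total step count: 13. Longest linear sequence: 9 steps (steps 5–13, from 10).

**Steps most likely to fail**

1. Step 13. The alkenylchromium may add slowly to the hindered methyl ketone (protodeiodination or oligomerisation taking over), or the facial selectivity at C8 may be poor or reversed in the pyran-locked chain. Fallback, setting out from 22 and returning at 27, with the order of ring formation changed: lactone 22 is cyclised first under the same Ni/Cr conditions to the 14-membered (8R)-8-hydroxy-13-[(triethylsilyl)oxy]cembra-3,6,15(17)-trien-16,14-olide F1, whose conformation is not restricted by the pyran. Its tertiary hydroxyl is capped (TESOTf, 2,6-lutidine) to give the 8,13-bis(triethylsilyl) ether F2. Shi epoxidation with the ent-ketone then gives the (3S,4S)-epoxide F3. CSA in MeOH/CH2Cl2 removes only the secondary silyl ether and closes the pyran transannularly to the 8-O-triethylsilyl ether of the target F4; the capped C8 oxygen cannot open the epoxide at C4. HF·pyridine then frees the C8 hydroxyl to give 27.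

2. Step 11. The Felkin/syn diastereocontrol may erode, or the α-silyloxy aldehyde may epimerise at C13 under the Lewis-acidic chromium conditions. Fallback, setting out from 19 (with 9) and returning at 22: the allyl nucleophile is changed to a configurationally defined boron reagent. Alcohol 19 is acetylated (Ac2O, DMAP) to methyl (5E,8Z)-3-acetoxy-9-iodo-6-methyl-2-methylidenenona-5,8-dienoate F5. Copper-catalysed SN2' borylation (B2pin2, CuCl, KOAc, DMF) gives methyl (2E,5E,8Z)-9-iodo-6-methyl-2-[(4,4,5,5-tetramethyl-1,3,2-dioxaborolan-2-yl)methyl]nona-2,5,8-trienoate F6. Sc(OTf)3-catalysed allylboration of 9 through a closed chair transition state, then PPTS, gives lactone 22.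

3. Step 9. The C3=C4 double bond may migrate into conjugation with the aldehyde, or the vinylalane may add sluggishly. Fallback, setting out from 16 and returning at 19: the acrylate unit is introduced by a thiolate-triggered Michael–aldol sequence at low temperature. Me2AlSPh and methyl acrylate (CH2Cl2, −78 °C) convert 16 into methyl (5E,8Z)-3-hydroxy-9-iodo-6-methyl-2-[(phenylsulfanyl)methyl]nona-5,8-dienoate F7. NaIO4 oxidises it to methyl (5E,8Z)-3-hydroxy-9-iodo-6-methyl-2-[(phenylsulfinyl)methyl]nona-5,8-dienoate F8. Thermal syn-elimination of the sulfoxide (toluene, CaCO3, 110 °C) gives 19.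

Further compounds
F1 | step 13 | (1R,3E,6Z,8R,12S,13R,14S)-8-hydroxy-13-[(triethylsilyl)oxy]cembra-3,6,15(17)-trien-16,14-olide | C=C1C(=O)O[C@@H]2[C@H](O[Si](CC)(CC)CC)[C@@H](C)CCC[C@@](C)(O)/C=C\C/C(C)=C/C[C@H]12
F2 | step 13 | (1R,3E,6Z,8R,12S,13R,14S)-8,13-bis[(triethylsilyl)oxy]cembra-3,6,15(17)-trien-16,14-olide | C=C1C(=O)O[C@@H]2[C@H](O[Si](CC)(CC)CC)[C@@H](C)CCC[C@@](C)(O[Si](CC)(CC)CC)/C=C\C/C(C)=C/C[C@H]12
F3 | step 13 | (3S,4S)-3,4-epoxide of F2 | C=C1C(=O)O[C@@H]2[C@H](O[Si](CC)(CC)CC)[C@@H](C)CCC[C@@](C)(O[Si](CC)(CC)CC)/C=C\C[C@]3(C)O[C@H]3C[C@H]12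
F4 | step 13 | 8-O-triethylsilyl ether of 27 | C=C1C(=O)O[C@@H]2[C@@H]3O[C@H](C[C@H]12)[C@@](C)(O)C/C=C\[C@](C)(O[Si](CC)(CC)CC)CCC[C@@H]3C
F5 | step 11 | methyl (5E,8Z)-3-acetoxy-9-iodo-6-methyl-2-methylidenenona-5,8-dienoate | C=C(C(=O)OC)C(OC(C)=O)C/C=C(\C)C/C=C\I
F6 | step 11 | methyl (2E,5E,8Z)-9-iodo-6-methyl-2-[(4,4,5,5-tetramethyl-1,3,2-dioxaborolan-2-yl)methyl]nona-2,5,8-trienoate | COC(=O)C(/CB1OC(C)(C)C(C)(C)O1)=C/C/C=C(\C)C/C=C\I
F7 | step 9 | methyl (5E,8Z)-3-hydroxy-9-iodo-6-methyl-2-[(phenylsulfanyl)methyl]nona-5,8-dienoate | COC(=O)C(CSc1ccccc1)C(O)C/C=C(\C)C/C=C\I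
F8 | step 9 | methyl (5E,8Z)-3-hydroxy-9-iodo-6-methyl-2-[(phenylsulfinyl)methyl]nona-5,8-dienoate | COC(=O)C(CS(=O)c1ccccc1)C(O)C/C=C(\C)C/C=C\I
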